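**Retrosynthetic overview**

1. Target ⇐ tert-butyl ester cleavage ⇐ C11 benzoylation ⇐ 8β-OH-directed reduction of a C11 ketone ⇐ acetolysis of a 7β,8β-epoxy alcohol ⇐ bicyclic Δ7-ene-11,14-dione.
2. Ring B (formed second): C9–C10 by intramolecular Michael addition (C9 and C10 follow from C5); C7=C8 by aldol condensation of the ring C ketone with a chiral aldehyde–enoate.
3. Ring C (formed first): enantioconvergent palladium-catalysed five-to-six ring expansion (semipinacol-type 1,2-shift) of a 1-dienyl-3-methoxycyclopentenol made from 3-methoxycyclopent-2-enone and chloroprene; it sets the C13 methyl/vinyl quaternary centre.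
4. Aldehyde–enoate: SeO2 oxidation of a senecioate, two-carbon Wittig extension, then iminium-catalysed Mukaiyama–Michael addition of an isobutyrate ketene acetal (sets C5).

**Assumptions and conventions**

- Assumption: tert-butyl 3-methylbut-2-enoate and tert-butyl 2-methylpropanoate are bought as such; their tert-butyl groups are the protecting groups of the two carboxylic acids of the target.
- Locants for bicyclic compounds follow the diterpenoid numbering of the target: ring B = C5–C10; ring C = C8, C9, C11–C14 (C14 = ring ketone carbon, C13 = quaternary carbon with CH3-17 and vinyl C15=C16). C10 carries CH3-20 and the C1H2–C2O2R arm; C5 carries the C4(CH3)2–C3O2R arm. β = face of CH3-20, α = the opposite face.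
- "Secodiester core" = this bicycle with 5α-H, 9α-H, 10β-CH3, 10α-CH2CO2tBu, 5β-C(CH3)2CO2tBu, 13β-CH3 and 13α-vinyl.
- The catalyst enantiomer in step 6 is assigned from the usual models and has not been verified; the antipode is used if the observed sense is opposite. In step 2 whichever ligand enantiomer delivers the drawn configuration is taken.

**Route**

Step 1
Reactants: 1 3-methoxycyclopent-2-en-1-one; 2 2-chlorobuta-1,3-diene (chloroprene)
Product: 4 1-(buta-1,3-dien-2-yl)-3-methoxycyclopent-2-en-1-ol (racemic), via buta-1,3-dien-2-ylmagnesium chloride 3 (not isolated)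
Conditions: 2, Mg, ZnCl2 (cat.), THF, reflux; then 1, 0 °C; aqueous NaHCO3 work-up (no acid)
Reagents that add atoms: none
Why: Grignard 1,2-addition to a vinylogous ester (first stage of a Stork–Danheiser sequence, stopped before acid hydrolysis); the carbinol centre is racemic and is destroyed in step 2.

Step 2
Reactants: 4 1-(buta-1,3-dien-2-yl)-3-methoxycyclopent-2-en-1-ol (racemic)
Product: 5 (2S)-2-ethenyl-4-methoxy-2-methylcyclohex-3-en-1-one
Conditions: Pd2(dba)3·CHCl3 (2.5 mol %), trans-N,N′-(cyclohexane-1,2-diyl)bis[2-(diphenylphosphanyl)benzamide] (7.5 mol %) of the enantiomeric series that gives (2S)-5, PhCO2H (10 mol %), Et3N (10 mol %), ClCH2CH2Cl, 40 °C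
Reagents that add atoms: none
Why: Proposed new method: zerovalent palladium and benzoic acid give a palladium hydride that adds to the terminal CH2 of the 2-substituted diene to form a cationic π-allyl complex of divalent palladium; the electron-rich β-carbon of the methyl enol ether then shifts from the carbinol carbon to the methyl-bearing allyl terminus anti to palladium while benzoate removes the O–H proton (semipinacol/Wagner–Meerwein 1,2-shift, formally through a donor–acceptor cyclopropane), which enlarges the five-membered ring to the six-membered ketone and returns zerovalent palladium; π–σ–π exchange through the CH2 terminus lets the chiral ligand choose the allyl face, so both enantiomers of 4 converge on the (S) quaternary centre (the old carbinol centre becomes C=O); the closest known reaction type is the palladium-catalysed asymmetric Wagner–Meerwein ring expansion of allenyl- and alkenylcyclobutanols to 2-vinylcyclopentanones, which has not been shown for an unstrained five-membered ring, a diene-derived allyl or an enol-ether migrating group.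

Step 3
Reactants: 6 tert-butyl 3-methylbut-2-enoate
Product: 7 tert-butyl (2E)-3-methyl-4-oxobut-2-enoate
Conditions: SeO2 (1.1 equiv), 1,4-dioxane, 90 °C
Reagents that add atoms: selenium dioxide O=[Se]=O
Why: Riley allylic oxidation; the methyl group trans to the ester is oxidised to the aldehyde, giving the (E)-enal.

Step 4
Reactants: 7 tert-butyl (2E)-3-methyl-4-oxobut-2-enoate
Product: 8 tert-butyl (2E,4E)-3-methyl-6-oxohexa-2,4-dienoate
Conditions: Ph3P=CHCHO (1.0 equiv), toluene, 60 °C
Reagents that add atoms: (triphenylphosphoranylidene)acetaldehyde O=CC=P(c1ccccc1)(c1ccccc1)c1ccccc1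
Why: Wittig olefination with a stabilised ylide gives the (E)-alkene; one equivalent limits double homologation.

Step 5
Reactants: 9 tert-butyl 2-methylpropanoate
Product: 10 [(1-tert-butoxy-2-methylprop-1-en-1-yl)oxy]trimethylsilane
Conditions: LiN(iPr)2, THF, −78 °C; Me3SiCl, −78 to 0 °C
Reagents that add atoms: chlorotrimethylsilane C[Si](C)(C)Cl
Why: Ester enolisation and O-silylation give the tetrasubstituted silyl ketene acetal (no geometry issue, no stereocentre).

Step 6
Reactants: 8 tert-butyl (2E,4E)-3-methyl-6-oxohexa-2,4-dienoate; 10 [(1-tert-butoxy-2-methylprop-1-en-1-yl)oxy]trimethylsilane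
Product: 11 di-tert-butyl (2E,4R)-3,5,5-trimethyl-4-(2-oxoethyl)hex-2-enedioate
Conditions: (2R,5R)-5-benzyl-2-tert-butyl-3-methylimidazolidin-4-one·CF3CO2H (20 mol %), CH2Cl2/H2O (10:1), −40 °C
Reagents that add atoms: none
Why: Iminium-catalysed Mukaiyama–Michael addition; the ketene acetal adds 1,4 to the (E)-iminium ion on the face left open by the benzyl group of the (2R,5R) catalyst, which sets C5 as (R), and the ester-polarised distal double bond is not attacked.

Step 7
Reactants: 5 (2S)-2-ethenyl-4-methoxy-2-methylcyclohex-3-en-1-one; 11 di-tert-butyl (2E,4R)-3,5,5-trimethyl-4-(2-oxoethyl)hex-2-enedioate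
Product: 13 di-tert-butyl (2E,4R)-4-{(2E)-2-[(3S)-3-ethenyl-5-methoxy-3-methyl-2-oxocyclohex-4-en-1-ylidene]ethyl}-3,5,5-trimethylhex-2-enedioate, via aldol adduct 12 (not isolated)
Conditions: LiN(iPr)2, THF, −78 °C; then 11; then MsCl, −78 to 0 °C; then DBU, 23 °C
Reagents that add atoms: none
Why: Directed aldol addition from the only enolisable position of 5 (C8), then mesylation and E1cB elimination (aldol condensation) give the thermodynamically preferred (E)-alkylidene ketone, in which C6 is cis to C9 as ring B needs; no new stereocentre.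

Step 8
Reactants: 13 di-tert-butyl (2E,4R)-4-{(2E)-2-[(3S)-3-ethenyl-5-methoxy-3-methyl-2-oxocyclohex-4-en-1-ylidene]ethyl}-3,5,5-trimethylhex-2-enedioate
Product: 15 Δ7-ene-11,14-dione of the secodiester core, via diketone 14 (not isolated)
Conditions: 0.5 M HCl, THF, 0 °C; crude 14, then KN(SiMe3)2, THF, −78 to −40 °C; AcOH quench at −78 °C
Reagents that add atoms: water O
Why: Enol ether hydrolysis unmasks the C11 ketone, whose potassium dienolate (C9) closes ring B by a 6-exo-trig intramolecular Michael addition through a chair-like transition state with the C(CH3)2CO2tBu group equatorial and, to avoid A(1,3) strain with H-5, the enoate CH pseudo-equatorial, so that C10 receives an axial β-CH3 cis to the C5 substituent and C9 an α-H with C11 equatorial; the cold quench keeps the C7=C8 double bond in place.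

Step 9
Reactants: 15 Δ7-ene-11,14-dione of the secodiester core
Product: 16 11β,14β-diol Δ7-ene of the secodiester core
Conditions: NaBH4, CeCl3·7H2O, MeOH, −40 to 0 °C
Reagents that add atoms: none
Why: Luche 1,2-reduction; hydride attacks both ketones from the α face, anti to the axial methyl groups on C10 and C13, giving the axial 11β-ol and the 14β-ol, two temporary centres that steer steps 10 and 11 and are re-oxidised in step 12.

Step 10
Reactants: 16 11β,14β-diol Δ7-ene of the secodiester core
Product: 17 7β,8β-epoxy-11β,14β-diol of the secodiester core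
Conditions: VO(acac)2 (5 mol %), tBuOOH, CH2Cl2, 0 °C
Reagents that add atoms: tert-butyl hydroperoxide CC(C)(C)OO
Why: Hydroxyl-directed epoxidation; the axial homoallylic 11β-OH (on the β face next to C8) and the allylic 14β-OH deliver oxygen to the β face of C7=C8 against the steric bias, which sets C7 and C8, and the non-directed vinyl group is left untouched.

Step 11
Reactants: 17 7β,8β-epoxy-11β,14β-diol of the secodiester core
Product: 18 7α-acetoxy-8β,11β,14β-triol of the secodiester core
Conditions: Ti(OiPr)4 (1.5 equiv), AcOH (3 equiv), CH2Cl2, 23 °C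
Reagents that add atoms: acetic acid CC(=O)O
Why: Titanium-mediated opening of a 2,3-epoxy alcohol at the carbon remote from the carbinol (here C7) by acetic acid; SN2 attack from the α face (trans-diaxial, Fürst–Plattner) gives the 7α-acetate and the tertiary 8β-alcohol in one step.

Step 12
Reactants: 18 7α-acetoxy-8β,11β,14β-triol of the secodiester core
Product: 19 7α-acetoxy-8β-hydroxy-11,14-dione of the secodiester core
Conditions: Dess–Martin periodinane (2.5 equiv), CH2Cl2, 23 °C
Reagents that add atoms: none
Why: Dess–Martin oxidation of the two secondary alcohols; the tertiary 8-OH and the acetate are inert, and neutral conditions avoid retro-aldol cleavage or β-elimination of the 8-hydroxy-11-ketone.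

Step 13
Reactants: 19 7α-acetoxy-8β-hydroxy-11,14-dione of the secodiester core
Product: 20 7α-acetoxy-8β,11α-dihydroxy-14-one of the secodiester core
Conditions: Me4NBH(OAc)3, AcOH/MeCN (1:1), −30 °C
Reagents that add atoms: none
Why: Evans–Saksena hydroxyl-directed reduction; the 8β-OH binds the acetoxyborohydride and delivers hydride to the β face of the C11 ketone (1,3-anti diol), giving the equatorial 11α-ol that external hydride does not give, while the C14 ketone between two fully substituted carbons is not reduced.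

Step 14
Reactants: 20 7α-acetoxy-8β,11α-dihydroxy-14-one of the secodiester core
Product: 21 7α-acetoxy-11α-benzoyloxy-8β-hydroxy-14-one of the secodiester core
Conditions: BzCl (1.5 equiv), pyridine, DMAP (cat.), 0 to 23 °C
Reagents that add atoms: benzoyl chloride O=C(Cl)c1ccccc1
Why: DMAP-catalysed acylation; only the secondary 11α-OH reacts, the tertiary 8β-OH does not.

Step 15
Reactants: 21 7α-acetoxy-11α-benzoyloxy-8β-hydroxy-14-one of the secodiester core
Product: 22 target diacid CNP0315860.1
Conditions: CF3CO2H/CH2Cl2 (1:4), 0 to 23 °C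
Reagents that add atoms: none
Why: Acidolysis of both tert-butyl esters with loss of isobutene; the acetate, the benzoate, the tertiary α-ketol and the vinyl group on a quaternary carbon are stable to CF3CO2H.

**Compound list**

1 | 3-methoxycyclopent-2-en-1-one | COC1=CC(=O)CC1 | starting material
2 | 2-chlorobuta-1,3-diene | C=CC(Cl)=C | starting material
3 | buta-1,3-dien-2-ylmagnesium chloride | C=CC(=C)[Mg]Cl | intermediate
4 | 1-(buta-1,3-dien-2-yl)-3-methoxycyclopent-2-en-1-ol (racemic) | C=CC(=C)C1(O)C=C(OC)CC1 | intermediate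
5 | (2S)-2-ethenyl-4-methoxy-2-methylcyclohex-3-en-1-one | C=C[C@@]1(C)C=C(OC)CCC1=O | intermediate
6 | tert-butyl 3-methylbut-2-enoate | CC(C)=CC(=O)OC(C)(C)C | starting material
7 | tert-butyl (2E)-3-methyl-4-oxobut-2-enoate | CC(C)(C)OC(=O)/C=C(C)/C=O | intermediate
8 | tert-butyl (2E,4E)-3-methyl-6-oxohexa-2,4-dienoate | CC(C)(C)OC(=O)/C=C(C)/C=C/C=O | intermediate
9 | tert-butyl 2-methylpropanoate | CC(C)C(=O)OC(C)(C)C | starting material
10 | [(1-tert-butoxy-2-methylprop-1-en-1-yl)oxy]trimethylsilane | CC(C)=C(OC(C)(C)C)O[Si](C)(C)C | intermediate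
11 | di-tert-butyl (2E,4R)-3,5,5-trimethyl-4-(2-oxoethyl)hex-2-enedioate | CC(C)(C)OC(=O)/C=C(C)/[C@H](C(C)(C)C(=O)OC(C)(C)C)CC=O | intermediate
12 | di-tert-butyl (2E,4R)-4-{2-[(3S)-3-ethenyl-5-methoxy-3-methyl-2-oxocyclohex-4-en-1-yl]-2-hydroxyethyl}-3,5,5-trimethylhex-2-enedioate (aldol adduct, mixture at the two new centres) | C=C[C@@]1(C)C=C(OC)CC(C(O)C[C@@H](C(C)(C)C(=O)OC(C)(C)C)/C(C)=C/C(=O)OC(C)(C)C)C1=O | intermediate
13 | di-tert-butyl (2E,4R)-4-{(2E)-2-[(3S)-3-ethenyl-5-methoxy-3-methyl-2-oxocyclohex-4-en-1-ylidene]ethyl}-3,5,5-trimethylhex-2-enedioate | C=C[C@@]1(C)C=C(OC)C/C(=C\C[C@@H](C(C)(C)C(=O)OC(C)(C)C)/C(C)=C/C(=O)OC(C)(C)C)C1=O | intermediate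
14 | di-tert-butyl (2E,4R)-4-{(2E)-2-[(3R)-3-ethenyl-3-methyl-2,5-dioxocyclohexylidene]ethyl}-3,5,5-trimethylhex-2-enedioate | C=C[C@@]1(C)CC(=O)C/C(=C\C[C@@H](C(C)(C)C(=O)OC(C)(C)C)/C(C)=C/C(=O)OC(C)(C)C)C1=O | intermediate
15 | Δ7-ene-11,14-dione of the secodiester core | C=C[C@@]1(C)CC(=O)[C@@H]2[C@@](C)(CC(=O)OC(C)(C)C)[C@H](C(C)(C)C(=O)OC(C)(C)C)CC=C2C1=O | intermediate
16 | 11β,14β-diol Δ7-ene of the secodiester core | C=C[C@@]1(C)C[C@H](O)[C@@H]2[C@@](C)(CC(=O)OC(C)(C)C)[C@H](C(C)(C)C(=O)OC(C)(C)C)CC=C2[C@@H]1O | intermediate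
17 | 7β,8β-epoxy-11β,14β-diol of the secodiester core | C=C[C@@]1(C)C[C@H](O)[C@@H]2[C@@](C)(CC(=O)OC(C)(C)C)[C@H](C(C)(C)C(=O)OC(C)(C)C)C[C@@H]3O[C@]23[C@@H]1O | intermediate
18 | 7α-acetoxy-8β,11β,14β-triol of the secodiester core | C=C[C@@]1(C)C[C@H](O)[C@@H]2[C@@](C)(CC(=O)OC(C)(C)C)[C@H](C(C)(C)C(=O)OC(C)(C)C)C[C@@H](OC(C)=O)[C@@]2(O)[C@@H]1O | intermediate
19 | 7α-acetoxy-8β-hydroxy-11,14-dione of the secodiester core | C=C[C@@]1(C)CC(=O)[C@@H]2[C@@](C)(CC(=O)OC(C)(C)C)[C@H](C(C)(C)C(=O)OC(C)(C)C)C[C@@H](OC(C)=O)[C@@]2(O)C1=O | intermediate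
20 | 7α-acetoxy-8β,11α-dihydroxy-14-one of the secodiester core | C=C[C@@]1(C)C[C@@H](O)[C@@H]2[C@@](C)(CC(=O)OC(C)(C)C)[C@H](C(C)(C)C(=O)OC(C)(C)C)C[C@@H](OC(C)=O)[C@@]2(O)C1=O | intermediate
21 | 7α-acetoxy-11α-benzoyloxy-8β-hydroxy-14-one of the secodiester core | C=C[C@@]1(C)C[C@@H](OC(=O)c2ccccc2)[C@@H]2[C@@](C)(CC(=O)OC(C)(C)C)[C@H](C(C)(C)C(=O)OC(C)(C)C)C[C@@H](OC(C)=O)[C@@]2(O)C1=O | intermediate
22 | CNP0315860.1: 7α-acetoxy-11α-benzoyloxy-8β-hydroxy-14-oxo-2,3-dioic acid with 13β-CH3 and 13α-vinyl; (5R,7R,8R,9S,10S,11R,13R) | C=C[C@@]1(C)C[C@@H](OC(=O)c2ccccc2)[C@@H]2[C@@](C)(CC(=O)O)[C@H](C(C)(C)C(=O)O)C[C@@H](OC(C)=O)[C@@]2(O)C1=O | target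

**Step count and risks**

Total step count: 15. Longest linear sequence: 12 steps (3, 4, 6, then 7 to 15).

The three steps most likely to fail:

Step 2 (the proposed ring expansion). The risks are ionisation of the acid-sensitive tertiary alcohol to the 3-substituted cyclopentenone and low turnover without ring strain. The fallback uses known reactions only, sets out from 1 and comes back at 5. Addition of (E)-but-2-en-2-ylmagnesium bromide to 1 gives 1-[(2E)-but-2-en-2-yl]-3-methoxycyclopent-2-en-1-ol F1. Hydroxyl-directed epoxidation (VO(acac)2, tBuOOH) gives 1-(2,3-dimethyloxiran-2-yl)-3-methoxycyclopent-2-en-1-ol F2. A Lewis-acid (ZnBr2) semipinacol rearrangement of this 2,3-epoxy alcohol enlarges the ring to 2-(1-hydroxyethyl)-4-methoxy-2-methylcyclohex-3-en-1-one F3. Dehydration with the Burgess reagent gives racemic 5, which is resolved by preparative chromatography on a chiral stationary phase into 5 and its enantiomer (2R)-2-ethenyl-4-methoxy-2-methylcyclohex-3-en-1-one F4.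

Step 8 (ring B closure). The risks are the crowded quaternary centre next to C5, retro-Michael reaction and drift of the C7=C8 double bond into ring C. The fallback sets out from 14 and comes back at 15. It replaces the anionic cyclisation by a Lewis-acid Mukaiyama–Michael addition of an isolated neutral nucleophile: 14 is silylated (TBSOTf, Et3N) to di-tert-butyl (2E,4R)-4-{(2E)-2-[(5R)-3-{[tert-butyl(dimethyl)silyl]oxy}-5-ethenyl-5-methyl-6-oxocyclohex-2-en-1-ylidene]ethyl}-3,5,5-trimethylhex-2-enedioate F5, which is cyclised by activation of the enoate with TiCl4 in CH2Cl2 at −78 °C and loses the silyl group on work-up to give 15.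

Step 10 (β-face epoxidation). The risk is delivery to the hindered β face against two axial methyl groups, with the α-epoxide as the competing product. The fallback sets out from 16 and comes back at 17. It uses two anti steps instead of a directed syn delivery: N-bromosuccinimide in aqueous THF forms the α-bromonium ion, which water opens at the tertiary C8 from the β face to give the 7α-bromo-8β,11β,14β-triol of the secodiester core F6; K2CO3 in MeOH then closes the 8β-alkoxide onto C7 to give the 7β,8β-epoxide 17.

**Further compounds**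

F1 | step 2 | 1-[(2E)-but-2-en-2-yl]-3-methoxycyclopent-2-en-1-ol (racemic) | C/C=C(\C)C1(O)C=C(OC)CC1
F2 | step 2 | 1-(2,3-dimethyloxiran-2-yl)-3-methoxycyclopent-2-en-1-ol (racemic, diastereomer mixture) | CC1OC1(C)C2(O)C=C(OC)CC2
F3 | step 2 | 2-(1-hydroxyethyl)-4-methoxy-2-methylcyclohex-3-en-1-one (racemic, diastereomer mixture) | CC(O)C1(C)C=C(OC)CCC1=O
F4 | step 2 | (2R)-2-ethenyl-4-methoxy-2-methylcyclohex-3-en-1-one | C=C[C@]1(C)C=C(OC)CCC1=O
F5 | step 8 | di-tert-butyl (2E,4R)-4-{(2E)-2-[(5R)-3-{[tert-butyl(dimethyl)silyl]oxy}-5-ethenyl-5-methyl-6-oxocyclohex-2-en-1-ylidene]ethyl}-3,5,5-trimethylhex-2-enedioate | C=C[C@@]1(C)CC(O[Si](C)(C)C(C)(C)C)=C/C(=C\C[C@@H](C(C)(C)C(=O)OC(C)(C)C)/C(C)=C/C(=O)OC(C)(C)C)C1=O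
F6 | step 10 | 7α-bromo-8β,11β,14β-triol of the secodiester core | C=C[C@@]1(C)C[C@H](O)[C@@H]2[C@@](C)(CC(=O)OC(C)(C)C)[C@H](C(C)(C)C(=O)OC(C)(C)C)C[C@@H](Br)[C@@]2(O)[C@@H]1O
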